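**Plan**

- Feature used: in the benzoate ring the ester-bearing carbon C1 sits between C2–OH and C6–alkyl, with OMe on C4. The C2/C4 oxygen pair is the 1,3-dioxygen pattern of a butadiene ketene acetal, and C1–C6 is the former triple bond of a 2-ynoate.
- Cuts, in retrosynthetic order: the two benzyl–O bonds of the resorcinol ring; ring bonds C1–C2 and C5–C6 of the benzoate (cycloaddition/aromatisation); the ester C(=O)–O bond.
- Further cuts in the acid: the carboxyl C–C bond (CO2) and the CH2–C(sp) bond made by epoxide opening. In the alcohol: the aryl–CH2 bond (Suzuki) and the CH2–CH2 bond made by epoxide opening.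
- Forward: both chains are grown from the same epoxide and joined as an ynoate ester. The benzoate ring is then built on that ester as the only ring-forming event, and hydrogenolysis finishes the route.
- Stereochemistry: both (R)-carbinol centres come from (R)-2-propyloxirane, opened at its CH2 carbon. No later step breaks a bond at either centre, since the ester is made by acyl activation.

Key step: step 10

Remark (assumption): metal salts of a product that exist only until aqueous work-up (alkoxides, carboxylates) are not numbered; organometallic species made in the flask and the intermediates of the cycloaddition are. The ketene-acetal geometry of the diene is left undefined because that carbon becomes aromatic.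

**Route**

Step 1
Reactants: 1 non-1-yne; 2 (R)-2-propyloxirane
Product: 4 (R)-tetradec-6-yn-4-ol, via lithium non-1-ynide 3 (not isolated)
Conditions: n-BuLi, THF, −78 °C; BF3·OEt2, then 2, −78 °C; aqueous work-up
Reagents that add atoms: none
Why: Yamaguchi–Hirao alkynylation, in which the lithium acetylide opens the BF3-activated epoxide by SN2 attack at the unsubstituted CH2 carbon, so the carbinol centre is carried over from 2 unchanged as (R).

Step 2
Reactants: 4 (R)-tetradec-6-yn-4-ol
Product: 5 (R)-tetradec-13-yn-4-ol
Conditions: KH, H2N(CH2)3NH2, rt (KAPA); then 4, 0 °C → rt; H2O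
Reagents that add atoms: none
Why: Alkyne zipper isomerisation, in which repeated propargyl/allenyl deprotonation–reprotonation moves the triple bond away from the alkoxide until the terminal acetylide traps it, while the carbinol C–H (deactivated by the adjacent alkoxide) is not touched and the (R) centre should be kept.

Step 3
Reactants: 5 (R)-tetradec-13-yn-4-ol
Product: 7 (12R)-12-hydroxypentadec-2-ynoic acid, via dilithium alkoxide acetylide 6 (not isolated)
Conditions: n-BuLi (2.2 equiv), THF, −78 → 0 °C; CO2 (g), −78 °C → rt; 1 M HCl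
Reagents that add atoms: carbon dioxide, O=C=O
Why: Carboxylation of a lithium acetylide, where only the carbanion forms a C–C bond with CO2 and any alkyl carbonate formed at the alkoxide oxygen reverts to the alcohol on acidification.

Step 4
Reactants: 7 (12R)-12-hydroxypentadec-2-ynoic acid
Product: 8 (12R)-12-acetoxypentadec-2-ynoic acid
Conditions: Ac2O (3 equiv), pyridine, CH2Cl2, 0 °C → rt; then H2O–THF, rt; 1 M HCl
Reagents that add atoms: acetic anhydride, CC(=O)OC(C)=O
Why: Standard O-acetylation of a secondary alcohol in a hydroxy acid, the mixed anhydride formed at the carboxyl group being hydrolysed back to the acid during the aqueous stir, with the carbinol configuration not involved.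

Step 5
Reactants: 9 6-bromohex-1-ene; 2 (R)-2-propyloxirane
Product: 11 (R)-undec-10-en-4-ol, via hex-5-enylmagnesium bromide 10 (not isolated)
Conditions: Mg, THF; then CuI (10 mol %), 2, THF, −30 → 0 °C; H2O
Reagents that add atoms: none
Why: Copper-catalysed Grignard opening of a terminal epoxide, which should occur at the CH2 carbon only and leave the (R) centre of 2 intact.

Step 6
Reactants: 11 (R)-undec-10-en-4-ol; 12 1-bromo-3,5-bis(benzyloxy)benzene
Product: 14 (4R)-11-[3,5-bis(benzyloxy)phenyl]undecan-4-ol, via B-alkyl-9-BBN borane 13 (not isolated)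
Conditions: 9-BBN (2.2 equiv), THF, 0 °C → rt; then 12, PdCl2(dppf) (5 mol %), 3 M aq. NaOH, THF, 65 °C
Reagents that add atoms: none
Why: Anti-Markovnikov hydroboration followed by B-alkyl Suzuki–Miyaura coupling with the aryl bromide, with the excess borane covering any borinate formed at the carbinol (cleaved by the aqueous base) and the benzyl ethers inert.

Step 7
Reactants: 8 (12R)-12-acetoxypentadec-2-ynoic acid; 14 (4R)-11-[3,5-bis(benzyloxy)phenyl]undecan-4-ol
Product: 15 (4R)-11-[3,5-bis(benzyloxy)phenyl]undecan-4-yl (12R)-12-acetoxypentadec-2-ynoate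
Conditions: DCC, DMAP (0.1 equiv), CH2Cl2, 0 °C → rt
Reagents that add atoms: none
Why: Steglich esterification of an unhindered sp-substituted acid, which activates the acyl group and leaves the C–O bond of the alcohol intact, so the (R) centre of 14 is retained and the acetate is untouched.

Step 8
Reactants: 16 methyl acetoacetate
Product: 17 methyl (E)-3-methoxybut-2-enoate
Conditions: HC(OMe)3, conc. H2SO4 (cat.), rt
Reagents that add atoms: trimethyl orthoformate, COC(OC)OC
Why: Acid-catalysed ketalisation of the ketone carbonyl by the orthoformate followed by loss of methanol should give the conjugated (E)-enol ether.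

Step 9
Reactants: 17 methyl (E)-3-methoxybut-2-enoate
Product: 19 1,3-dimethoxy-1-(trimethylsilyloxy)buta-1,3-diene, via lithium dienolate 18 (not isolated)
Conditions: LDA, THF, −78 °C; TMSCl, −78 °C → rt; distillation
Reagents that add atoms: chlorotrimethylsilane, C[Si](C)(C)Cl
Why: γ-Deprotonation of the vinylogous ester gives the extended enolate, which TMSCl traps on oxygen to give the silyl ketene acetal diene (standard preparation of a Brassard-type diene).

Step 10
Reactants: 15 (4R)-11-[3,5-bis(benzyloxy)phenyl]undecan-4-yl (12R)-12-acetoxypentadec-2-ynoate; 19 1,3-dimethoxy-1-(trimethylsilyloxy)buta-1,3-diene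
Product: 22 (4R)-11-[3,5-bis(benzyloxy)phenyl]undecan-4-yl 2-[(9R)-9-acetoxydodecyl]-6-hydroxy-4-methoxybenzoate, via cycloadduct 20 (not isolated), via dienone 21 (not isolated)
Conditions: 19 (4 equiv, added in portions), toluene, sealed tube, 120 °C; then 1 M HCl, THF, rt
Reagents that add atoms: none
Why: The electron-rich 1,3-dioxygenated diene 19 should add to the electron-poor triple bond of 15 in a normal-demand, strongly asynchronous [4+2] cycloaddition, the known Diels–Alder reaction of 1-alkoxy-1-silyloxy dienes with acetylenic esters that leads to salicylates. The six-membered carbocycle closes intermolecularly from the four diene carbons and the two alkyne carbons, the CH2 terminus of 19 bonding to the β-carbon and the ketene-acetal carbon to the α-carbon of the ynoate, to give cyclohexa-1,4-diene 20. Its mixed methyl silyl ketal loses methoxytrimethylsilane to give dienone 21, which enolises to the chelated phenol 22; loss of methanol and hydrolysis of the aryl silyl ether on acidic work-up would lead to the same phenol. No lasting stereocentre is created, since the ketal carbon of 20 forms as a mixture and is destroyed on aromatisation, and the two remote carbinol centres are untouched. The step needs regioselectivity, which the matched polarisation secures (most nucleophilic diene terminus CH2, most electrophilic alkyne carbon Cβ), so that OH ends ortho and OMe para to the ester, while the neutral thermal conditions spare the acetate, the benzyl ethers and the secondary ester. Because a β-alkyl ynoate is a slow dienophile, the diene is used in excess and added in portions at 120 °C.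

Step 11
Reactants: 22 (4R)-11-[3,5-bis(benzyloxy)phenyl]undecan-4-yl 2-[(9R)-9-acetoxydodecyl]-6-hydroxy-4-methoxybenzoate
Product: 23 5'-methoxy-integracin A, (4R)-11-(3,5-dihydroxyphenyl)undecan-4-yl 2-[(9R)-9-acetoxydodecyl]-6-hydroxy-4-methoxybenzoate
Conditions: H2 (1 atm), 10% Pd/C, EtOAc, rt
Reagents that add atoms: none
Why: Hydrogenolysis of the two aryl benzyl ethers over palladium, under which the acetate, the hindered benzoate ester, the arenes and both carbinol centres should be stable.

**Compound list**

1 | non-1-yne | C#CCCCCCCC | starting material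
2 | (R)-2-propyloxirane | CCC[C@@H]1CO1 | starting material
3 | lithium non-1-ynide (formed in the flask) | [Li+].[C-]#CCCCCCCC | intermediate
4 | (R)-tetradec-6-yn-4-ol | CCC[C@@H](O)CC#CCCCCCCC | intermediate
5 | (R)-tetradec-13-yn-4-ol | CCC[C@@H](O)CCCCCCCCC#C | intermediate
6 | dilithium (R)-tetradec-13-yn-14-id-4-olate (formed in the flask) | [Li+].[Li+].CCC[C@@H]([O-])CCCCCCCCC#[C-] | intermediate
7 | (12R)-12-hydroxypentadec-2-ynoic acid | CCC[C@@H](O)CCCCCCCCC#CC(=O)O | intermediate
8 | (12R)-12-acetoxypentadec-2-ynoic acid | CCC[C@H](CCCCCCCCC#CC(=O)O)OC(C)=O | intermediate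
9 | 6-bromohex-1-ene | C=CCCCCBr | starting material
10 | hex-5-enylmagnesium bromide (formed in the flask) | C=CCCCC[Mg]Br | intermediate
11 | (R)-undec-10-en-4-ol | CCC[C@@H](O)CCCCCC=C | intermediate
12 | 1-bromo-3,5-bis(benzyloxy)benzene | Brc1cc(OCc2ccccc2)cc(OCc2ccccc2)c1 | starting material
13 | (4R)-11-(9-borabicyclo[3.3.1]nonan-9-yl)undecan-4-ol (formed in the flask) | CCC[C@@H](O)CCCCCCCB1C2CCCC1CCC2 | intermediate
14 | (4R)-11-[3,5-bis(benzyloxy)phenyl]undecan-4-ol | CCC[C@@H](O)CCCCCCCc1cc(OCc2ccccc2)cc(OCc2ccccc2)c1 | intermediate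
15 | (4R)-11-[3,5-bis(benzyloxy)phenyl]undecan-4-yl (12R)-12-acetoxypentadec-2-ynoate | CCC[C@H](CCCCCCCCC#CC(=O)O[C@H](CCC)CCCCCCCc1cc(OCc2ccccc2)cc(OCc2ccccc2)c1)OC(C)=O | intermediate
16 | methyl acetoacetate | CC(=O)CC(=O)OC | starting material
17 | methyl (E)-3-methoxybut-2-enoate | CO/C(C)=C/C(=O)OC | intermediate
18 | lithium 1,3-dimethoxybuta-1,3-dien-1-olate (formed in the flask) | [Li+].C=C(OC)C=C(OC)[O-] | intermediate
19 | 1,3-dimethoxy-1-(trimethylsilyloxy)buta-1,3-diene (ketene-acetal geometry undefined) | C=C(OC)C=C(OC)O[Si](C)(C)C | intermediate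
20 | (4R)-11-[3,5-bis(benzyloxy)phenyl]undecan-4-yl 2-[(9R)-9-acetoxydodecyl]-4,6-dimethoxy-6-(trimethylsilyloxy)cyclohexa-1,4-diene-1-carboxylate (both configurations at C6; formed in the flask) | CCC[C@H](CCCCCCCCC1=C(C(=O)O[C@H](CCC)CCCCCCCc2cc(OCc3ccccc3)cc(OCc3ccccc3)c2)C(OC)(O[Si](C)(C)C)C=C(OC)C1)OC(C)=O | intermediate
21 | (4R)-11-[3,5-bis(benzyloxy)phenyl]undecan-4-yl 2-[(9R)-9-acetoxydodecyl]-4-methoxy-6-oxocyclohexa-1,4-diene-1-carboxylate (formed in the flask) | CCC[C@H](CCCCCCCCC1=C(C(=O)O[C@H](CCC)CCCCCCCc2cc(OCc3ccccc3)cc(OCc3ccccc3)c2)C(=O)C=C(OC)C1)OC(C)=O | intermediate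
22 | (4R)-11-[3,5-bis(benzyloxy)phenyl]undecan-4-yl 2-[(9R)-9-acetoxydodecyl]-6-hydroxy-4-methoxybenzoate | CCC[C@H](CCCCCCCCc1cc(OC)cc(O)c1C(=O)O[C@H](CCC)CCCCCCCc1cc(OCc2ccccc2)cc(OCc2ccccc2)c1)OC(C)=O | intermediate
23 | 5'-methoxy-integracin A, (4R)-11-(3,5-dihydroxyphenyl)undecan-4-yl 2-[(9R)-9-acetoxydodecyl]-6-hydroxy-4-methoxybenzoate | CCC[C@H](CCCCCCCCc1cc(OC)cc(O)c1C(=O)O[C@H](CCC)CCCCCCCc1cc(O)cc(O)c1)OC(C)=O | target

**Step count**

Total: 11 steps. Longest linear sequence: 7 steps (1, 2, 3, 4, 7, 10, 11).

**Steps most likely to fail**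

1. Step 10. The acyclic ketene acetal may be consumed by thermal silyl migration and oligomerisation faster than it adds to the slow β-alkyl ynoate, so that 15 stays largely unconverted. The fallback sets out from 15 and returns at 22, replacing the acyclic diene by a thermally robust cyclic one and the aromatisation by a Diels–Alder/retro-Diels–Alder (Alder–Rickert) sequence. Dimedone would be bis-silylated (TBSOTf, Et3N) to 1,3-bis(tert-butyldimethylsilyloxy)-5,5-dimethylcyclohexa-1,3-diene F1. Heating 15 with this diene at 140–160 °C should give the bicyclo[2.2.2]octadiene adduct F2, which expels 2-methylpropene in the flask to leave the 4,6-bis(silyloxy)benzoate F3. HF·pyridine in THF would free the 4,6-dihydroxybenzoate F4. MeI and K2CO3 in acetone should then methylate only the non-chelated hydroxyl para to the ester, the ortho hydroxyl being held by the hydrogen bond to the ester carbonyl, which gives 22.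

2. Step 2. The isomerisation may stall at mixtures of internal alkynes that cannot be separated from the terminal one, or the strongly basic medium may degrade the alkynol. The fallback sets out from 2 and returns at 5, bringing in the terminal alkyne ready-made so that steps 1 and 2 are both replaced. Lithium trimethylsilylacetylide would be alkylated with excess 1,7-dibromoheptane (THF–DMPU) to (9-bromonon-1-yn-1-yl)trimethylsilane F5. Its Grignard reagent, [9-(trimethylsilyl)non-8-yn-1-yl]magnesium bromide F6, would open 2 at the CH2 carbon under CuI catalysis to give (R)-14-(trimethylsilyl)tetradec-13-yn-4-ol F7. K2CO3 in methanol removes the silyl group and gives 5.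

3. Step 4. Mixed-anhydride formation at the free carboxyl group may lead to oligoesters with the hydroxyl of a second molecule, or to conjugate addition of pyridine or acetate to the activated triple bond. The fallback sets out from 5 and returns at 8, reversing the order of events so that steps 3 and 4 are replaced. Compound 5 would first be acetylated (Ac2O, pyridine, DMAP) to (R)-tetradec-13-yn-4-yl acetate F8. The terminal C–H would then be carboxylated without an organolithium base (AgI cat., Cs2CO3, CO2, DMF, 50 °C; then dilute HCl), conditions under which the acetate should survive, giving 8 directly.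

**Further compounds**

F1 | step 10 | 1,3-bis(tert-butyldimethylsilyloxy)-5,5-dimethylcyclohexa-1,3-diene | CC1(C)CC(O[Si](C)(C)C(C)(C)C)=CC(O[Si](C)(C)C(C)(C)C)=C1
F2 | step 10 | (4R)-11-[3,5-bis(benzyloxy)phenyl]undecan-4-yl 3-[(9R)-9-acetoxydodecyl]-1,5-bis(tert-butyldimethylsilyloxy)-8,8-dimethylbicyclo[2.2.2]octa-2,5-diene-2-carboxylate | CCC[C@H](CCCCCCCCC1=C(C(=O)O[C@H](CCC)CCCCCCCc2cc(OCc3ccccc3)cc(OCc3ccccc3)c2)C2(O[Si](C)(C)C(C)(C)C)C=C(O[Si](C)(C)C(C)(C)C)C1C(C)(C)C2)OC(C)=O
F3 | step 10 | (4R)-11-[3,5-bis(benzyloxy)phenyl]undecan-4-yl 2-[(9R)-9-acetoxydodecyl]-4,6-bis(tert-butyldimethylsilyloxy)benzoate | CCC[C@H](CCCCCCCCc1cc(O[Si](C)(C)C(C)(C)C)cc(O[Si](C)(C)C(C)(C)C)c1C(=O)O[C@H](CCC)CCCCCCCc1cc(OCc2ccccc2)cc(OCc2ccccc2)c1)OC(C)=O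
F4 | step 10 | (4R)-11-[3,5-bis(benzyloxy)phenyl]undecan-4-yl 2-[(9R)-9-acetoxydodecyl]-4,6-dihydroxybenzoate | CCC[C@H](CCCCCCCCc1cc(O)cc(O)c1C(=O)O[C@H](CCC)CCCCCCCc1cc(OCc2ccccc2)cc(OCc2ccccc2)c1)OC(C)=O
F5 | step 2 | (9-bromonon-1-yn-1-yl)trimethylsilane | C[Si](C)(C)C#CCCCCCCCBr
F6 | step 2 | [9-(trimethylsilyl)non-8-yn-1-yl]magnesium bromide | C[Si](C)(C)C#CCCCCCCC[Mg]Br
F7 | step 2 | (R)-14-(trimethylsilyl)tetradec-13-yn-4-ol | CCC[C@@H](O)CCCCCCCCC#C[Si](C)(C)C
F8 | step 4 | (R)-tetradec-13-yn-4-yl acetate | CCC[C@H](CCCCCCCCC#C)OC(C)=O
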